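The alpha run and the zeta run share one recipe except for the initiator, 180 mM against 78 mM, yet at 12.0 h they stand apart in a way that bears on the four new flasks.

| flask | substrate | reagent | scavenger | initiator | remark | time |
|---|---|---|---|---|---|---|
| beta | 0.52 M | 1.3 M (in portions, 4) | 0.156 M | 21 mM | run made earlier; portions every 2.0 h |  |
| zeta | 0.52 M | 1.3 M (in portions, 4) | 0.156 M | 78 mM | run made earlier; portions every 2.0 h |  |
| alpha | 0.52 M | 1.3 M (in portions, 4) | 0.156 M | 180 mM | run made earlier; portions every 2.0 h |  |
| Wednesday's | 0.52 M | 1.30 M (in portions, 4) | 0.156 M | 25 mM | the portions of reagent follow each other after 2.0 h, the first at the start | 25 h |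
| Friday's | 0.52 M | 1.30 M (in portions, 4) | 0.156 M | 50 mM | the portions of reagent follow each other after 2.0 h, the first at the start | 25 h |
| Sunday's | 0.52 M | 1.30 M (in portions, 4) | 0.156 M | 100 mM | the portions of reagent follow each other after 2.0 h, the first at the start | 25 h |
| Thursday's | 0.52 M | 1.30 M (in portions, 4) | 0.156 M | 200 mM | the portions of reagent follow each other after 2.0 h, the first at the start | 25 h |

| run | time / h | product / % | substrate / % |
|---|---|---|---|
| beta | 1.00 | 0 | 98.3 |
| beta | 3.00 | 1.9 | 93.5 |
| beta | 6.00 | 7.7 | 83.0 |
| beta | 8.00 | 11.8 | 73.3 |
| beta | 12.0 | 19.5 | 57.9 |
| zeta | 1.00 | 1.4 | 95.4 |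
| zeta | 3.00 | 6.0 | 82.9 |
| zeta | 6.00 | 16.2 | 58.8 |
| zeta | 8.00 | 26.3 | 38.3 |
| zeta | 12.0 | 40.4 | 6.7 |
| alpha | 1.00 | 2.2 | 91.5 |
| alpha | 2.00 | 4.4 | 82.7 |
| alpha | 4.00 | 13.0 | 59.1 |
| alpha | 6.00 | 24.5 | 31.0 |
| alpha | 12.0 | 58.0 | 0 |

(each reading ± 0.5 percentage points)

- a species is counted by the substrate in it: one ended chains counts as two
- amounts and yields of product count idle adduct B too
- amounts and yields of released group count crystals and idle adduct A too
- given per volume of solution although it is solid: crystals
- steps that have been proposed: initiator -> 2 initiating radical; substrate + initiating radical -> capped initiator + first chain carrier; reagent + first chain carrier -> product + second chain carrier; substrate + second chain carrier -> released group + first chain carrier; first chain carrier -> ended carrier; 2 first chain carrier -> ended chains; crystals <-> released group; substrate + released group <-> idle adduct A; scavenger + released group -> scavenged by-product; reagent + product <-> idle adduct B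
- "hardly changes" means that all values lie within two and a half points (for a concentration: within two and a half percent of the largest)

- amount of product at the end, in percent of the substrate charged for Wednesday's, Friday's, Sunday's, Thursday's, in this order
- how the row runs (rises all the way / hardly changes / falls all the way / rises, then falls / falls, then rises)

At that time the alpha run reads substrate 0 % and product 58.0 %, so 42.0 % of the charge is neither. The zeta run reads 6.7 % and 40.4 %, so its gap is 52.9 %, larger than alpha's although it has less initiator. The gap therefore has two main parts, as I read it. In the proposed steps, each chain takes up one substrate when it starts, and that substrate leaves as ended carrier or ended chains, not as product. The other part is idle adduct A, which needs free substrate to stand.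

With alpha's substrate reading zero, I count its whole gap as lost. That gives what I call the initiation toll, the substrate lost for good per initiator charged: 1.21, a reading that carries the scatter. Taking this toll as fixed for this recipe, I estimate that the zeta run pays 18.2 %, and I read the remaining 35 percentage points of its gap as a store of idle adduct A.

My reckoning follows from this. With the toll held fixed, my estimate of the product is 76.7 % for Sunday's flask and a lower 53.3 % for Thursday's. At the low end, the beta run still holds 57.9 % substrate at 12.0 h, more than alpha's 0 %, so I expect Wednesday's flask to fall short through slow conversion instead. I therefore expect a row that rises and then falls.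

The forecast gives 42 %, 54 %, 62 % and 64 %, a row that rises all the way, and says: “The top end flattens and might turn over slightly”. Here my reckoning differs from it, since mine falls at the top.

The flasks end with product at 39.3 %, 57.5 %, 72.7 % and 61.9 %, so the row rises, then falls, turning at 89 mM of initiator.

initiator → 2 initiating radical (k = 0.0590 /h); substrate + initiating radical → capped initiator + first chain carrier (k = 3.20 × 10⁵ /M/h); reagent + first chain carrier → product + second chain carrier (k = 27000 /M/h); substrate + second chain carrier → released group + first chain carrier (k = 76000 /M/h); first chain carrier → ended carrier (k = 2200 /h); 2 first chain carrier → ended chains (k = 1.10 × 10⁶ /M/s); crystals ⇌ released group, rate k7*(cs7 - [released group]) while solid is left; crystals form when [released group] > cs7 (solubility = 0.390 M, k = 1.50 /h); substrate + released group ⇌ idle adduct A, settled at all times (K = 540 /M); scavenger + released group → scavenged by-product (k = 0.620 /M/h); reagent + product ⇌ idle adduct B, settled at all times (K = 0.430 /M) In Sunday's flask the substrate, the limiting reagent, stands at 0 %, and ended carrier plus ended chains hold 27.3 %. As a toll that is 1.42 per initiator, beside the 1.21 I read from the alpha run. Thursday's flask, its substrate at 0 %, pays 0.990, and its product stands above my estimate of 53.3 % yet below Sunday's, with 0.105 M of initiating radical present at 25.0 h.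

All runs stem from a simulated flask with made-up constants; scatter was added.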